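Percent of the free monomer charged is my unit: a species is counted by the free monomer in it, so a side product counts as two. The new flask carries more initiator than the green and violet runs, and I want to know how high monomer in chains climbs in it.

| setting | green | violet | flask |
|---|---|---|---|
| free monomer | 0.20 M | 0.20 M | 0.20 M |
| initiator | 0.19 mM | 0.29 mM | 0.38 mM |
| remark | run made earlier | run made earlier |  |
| time |  |  | 15 d |

- green (time / d: monomer in chains / %, free monomer / %): 0.333: 5.7, 90.9; 0.625: 7.7, 83.8; 1.25: 8.6, 70.4; 3.00: 7.0, 46.4; 6.00: 2.9, 31.6; 12.0: 0.5, 24.3
- violet (time / d: monomer in chains / %, free monomer / %): 0.333: 6.7, 89.0; 0.625: 9.5, 80.4; 1.25: 10.9, 63.7; 3.00: 9.6, 38.5; 6.00: 4.1, 23.9; 12.0: 1.0, 17.3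

(each reading ± 0.3 percentage points)

- a species is counted by the free monomer in it: one side product counts as two
- reactions considered so far: 2 growing radical -> dead chain; monomer in chains <-> isomer of the product; initiator -> 2 initiating radical; free monomer + growing radical -> monomer in chains + growing radical; free monomer + monomer in chains -> side product; monomer in chains -> over-reaction product; free monomer + initiating radical -> growing radical + monomer in chains

- time up to 15 d at which monomer in chains stands highest
- the amount of monomer in chains, in percent of the free monomer charged, at that time
- the first time at which monomer in chains reaches 8.6%, in the same percent, in d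

I follow the green run in slow motion. By 0.333 d free monomer in green has lost 9.10%, and more of that stands as monomer in chains, 5.7%, than in the other products together, so chain growth leads in green. The pseudo-first-order constant for the whole loss of free monomer over this first stretch reads 0.287 /d in green and 0.350 /d in violet, a ratio of 1.22. The root of the initiator ratio is 1.24, which is what a source proportional to c(initiator) gives against a pairwise end of growing radicals.

In the middle, both runs read their highest monomer in chains at 1.25 d: 8.6% in green and 10.9% in violet. With the top at the same reading, I take the lifetime of monomer in chains as common, and the height as making rate times lifetime.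

Late in green, the constant of free monomer sinks to 0.0438 /d between 6.00 d and 12.0 d, and monomer in chains drains to 0.5%.

Dividing the highest reading by the root of the equivalents of initiator, green gives 2.79 and violet 2.86. Their mean, 2.83, is what I carry, a value read from scattered readings: the peak number, the highest amount of monomer in chains as a fraction of the free monomer charged, divided by the root of the equivalents of initiator. For the new flask my reckoning gives 12.3%.

The forecast, holding that “the rate goes as √[initiator]”, stands higher: 12.7% (12.1% to 13.3%) at 1.4 d (1.05 d to 1.8 d), with the level reached at 0.42 d (0.37 d to 0.47 d).

The new flask tops at 12.3% at 1.28 d and reaches the level at 0.393 d, each inside the forecast's range.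

    2 growing radical → dead chain (k = 4.00 × 10⁷ /M/s)
    monomer in chains ⇌ isomer of the product (K = 0.360, k = 0.0200 /h)
    initiator → 2 initiating radical (k = 0.0250 /h)
    free monomer + growing radical → monomer in chains + growing radical, rate k4*[growing radical]*[free monomer] (k = 1.80 × 10⁶ /M/h)
    free monomer + monomer in chains → side product (k = 0.250 /M/h)
    monomer in chains → over-reaction product (k = 0.0130 /h)
    free monomer + initiating radical → growing radical + monomer in chains (k = 2.60 × 10⁷ /M/h)

The peak number of the new flask comes to 2.82, against the carried 2.83. A neighbour charged with 9.5 × 10⁻⁵ M of initiator, its free monomer as in the new flask, takes the same reckoning: 2.83 times the root of its equivalents gives 6.16%. Its simulated top is 6.56%, so the peak number of the neighbour comes to 3.01, higher than the carried value.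

The numbers in the tables come from a simulation from invented constants.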